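The number I began with was 4.57 min, the relaxation half-life of target and isomer of the product at −20 °C: the natural log of two over the sum of the forward and backward isomerisation constants, the time in which isomerisation by itself halves the pair's distance from equilibrium.

in all of them: starting material 0.089 M; first nucleophile 0.267 M; second nucleophile 0.160 M; time 8.0 min
- theta: temperature −35 °C
- beta: temperature −5 °C
- alpha: temperature −20 °C

    starting material → intermediate (k1 = 0.00750 s⁻¹, Ea1 = 74.0 kJ mol⁻¹)
    first nucleophile + intermediate → target (k2 = 5.94 M⁻¹ s⁻¹, Ea2 = 49.0 kJ mol⁻¹)
    second nucleophile + intermediate → other capture product (k3 = 1.94 M⁻¹ s⁻¹, Ea3 = 44.0 kJ mol⁻¹)
    first nucleophile → decomposed reagent (k4 = 0.00173 s⁻¹, Ea4 = 72.0 kJ mol⁻¹)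
    target ⇌ isomer of the product (K5 = 2.48, k5 = 0.00180 s⁻¹, Ea5 = 68.0 kJ mol⁻¹, ΔH5 = −6.00 kJ mol⁻¹)
    (constants at −20 °C)

- constants are those at −20 °C; use the activation energies and enthalpies for any other temperature

- the best flask by share of target in all that became target or other capture product or isomer of the product; "all alike" if 1.5 percentage points covers them all (theta / beta / alpha / all alike)
- share of target in all that became target or other capture product or isomer of the product, theta
- share of target in all that became target or other capture product or isomer of the product, beta
- share of target in all that became target or other capture product or isomer of the product, alpha

I kept a ledger for alpha, whose constants stand as given. Starting material is the limiting reagent, its charge being smaller than that of first nucleophile.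

1. Starting material left at 8.0 min: first-order decay leaves 2.73% of the charge.

2. Intermediate: its lifetime at the charges is 0.527 s, against 133 s for starting material, so I booked hardly any there (a steady state).

3. Capture: I froze c(second nucleophile) at its charge and c(first nucleophile) at the 0.212 M that decomposition alone leaves after one lifetime of starting material. The target side then takes 80.2% of each capture. Other capture product is booked at 19.3% of the charge, and the pair at 78.0%.

4. Inside the pair: equilibrium leaves target 28.7% of the pair. Each portion made relaxes with the half-life 4.57 min, and summing over the making leaves an excess weight of 0.407. Target is booked at 45.7% of the charge and isomer of the product at 32.3%.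

5. The books close on the charge, and my share of target in alpha was 47.0%.

6. The other flasks: isomerisation speeds up by a factor of 47 from coldest to hottest. Placing alpha at the geometric middle gave roughly 31.3 min for theta, longer than 8.0 min, and roughly 0.667 min for beta, shorter than 8.0 min. So I expected theta best and beta worst, without a number for either.

The forecast gave 76.5% for theta, 46% for alpha and 25.7% for beta, and so theta, on the ground that “the real difference comes from isomerisation of the target”. For alpha it stood a little below my figure.

The flasks gave 75.7% in theta, 45.6% in alpha and 25.8% in beta, so theta stood best. At 8.00 min alpha made target at 0.232 of the rate at which it lost it, each step taken net, holding target 44.3% and isomer of the product 32.0% of the charge, so target was 58.1% of the pair. Carrying 4.57 min over the 12.0 min to the later reading of alpha, I reckoned the excess over 28.7% down and target at 33.5% of the pair, leaving out the little target still to be made. At 20.0 min alpha held target 26.3% and isomer of the product 51.6%, which is 33.8%.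

(The rate constants stand for no real mixture; no experiment stands behind them.)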